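**Plan**
- Retrosynthesis: cut the geranyl O–C bond, then the C3–OH bond, then the C2–H/C3–H pair (back to a flat flavone), and last ring C at C4–C4a, C3–C4 and O1–C2.
- Enabling feature: C4 is a carbonyl carbon between aryl carbon C4a and C3, and O1 sits on the ring-A carbon ortho to C4a, so ring C maps onto an ortho-iodophenol, carbon monoxide and an arylacetylene.
- Forward: ring A (benzyl-protected iodophenol) and ring B (silylated catechol acetylene) are prepared separately, ring C is closed between them with CO in one flask, and the geranyl chain is attached in the penultimate step.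
- Stereochemistry: C2 comes from catalyst-controlled asymmetric hydrogenation of the flavone (2S in the flavanone, named 2R once O3 is present); C3 comes from substrate-controlled epoxidation of the enol ether anti to the C2 aryl group (3R, trans).

Key step: step 4

Assumption: the (R,R) carbene ligand is written for step 5; its sense of induction on this flavone has to be confirmed, and the (S,S) ligand would be used if the (2R)-flavanone were to result.

**Route**

Step 1
Reactants: 1 3-(benzyloxy)phenol
Product: 2 5-(benzyloxy)-2-iodophenol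
Conditions: I2 (1.0 equiv), NaHCO3, THF/H2O, 0 °C → rt
Reagents that add atoms: iodine, II
Why: Electrophilic aromatic iodination of the phenol, expected by analogy with 3-methoxyphenol under the same conditions to occur ortho to the hydroxyl and para to the ether oxygen, with the para-to-hydroxyl isomer as a minor product to be removed by chromatography.

Step 2
Reactants: 3 3,4-dihydroxybenzaldehyde
Product: 4 3,4-bis(tert-butyldimethylsilyloxy)benzaldehyde
Conditions: TBSCl (2.4 equiv), imidazole, DMF, rt
Reagents that add atoms: tert-butyldimethylsilyl chloride, CC(C)(C)[Si](C)(C)Cl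
Why: Imidazole-promoted silyl ether formation on both catechol hydroxyls, a standard protection that leaves the aldehyde untouched.

Step 3
Reactants: 4 3,4-bis(tert-butyldimethylsilyloxy)benzaldehyde
Product: 5 4-ethynyl-1,2-bis(tert-butyldimethylsilyloxy)benzene
Conditions: TMSCHN2, LiN(i-Pr)2, THF, −78 °C → rt
Reagents that add atoms: trimethylsilyldiazomethane, C[Si](C)(C)C=[N+]=[N-]
Why: Colvin homologation, in which lithiated trimethylsilyldiazomethane adds to the aldehyde, Peterson elimination and loss of N2 give an alkylidene carbene, and its 1,2-hydrogen shift gives the terminal alkyne under aprotic conditions that spare the aryl silyl ethers.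

Step 4
Reactants: 2 5-(benzyloxy)-2-iodophenol; 5 4-ethynyl-1,2-bis(tert-butyldimethylsilyloxy)benzene; 6 carbon monoxide
Product: 9 7-(benzyloxy)-2-[3,4-bis(tert-butyldimethylsilyloxy)phenyl]-4H-chromen-4-one, via ynone 7 (not isolated), via enaminone 8 (not isolated)
Conditions: PdCl2(dppf) (5 mol%), Et2NH, CO (20 bar), 100 °C, no copper co-catalyst
Reagents that add atoms: carbon monoxide 6, [C-]#[O+] (the numbered reactant; no other reagent adds atoms)
Why: Zerovalent palladium formed from PdCl2(dppf) inserts into the C–I bond of 2, CO insertion gives an aroylpalladium iodide, and its copper-free coupling with the amine-activated alkyne 5 forms the C4–C4a and C3–C4 bonds of ynone 7. Diethylamine then adds to the ynone to give enaminone 8, and the ortho phenol displaces the amine at the same carbon by addition–elimination, forming O1–C2 and regenerating the amine. The closest known reaction is the palladium-catalysed carbonylative Sonogashira coupling–cyclisation of 2-iodophenols with arylacetylenes in a secondary amine, an established flavone synthesis. Ring C closes in a 6-endo mode (6-endo-dig with respect to the alkyne, realised as a 6-endo-trig addition–elimination on the enaminone). No stereocentre is formed, so the selectivities needed are carbonylation before C–C coupling (otherwise a 2-arylbenzofuran) and 6-endo over 5-exo oxygen attack (otherwise an aurone). CO under pressure without copper should secure the first, and the enaminone, in which the amine-bearing carbon is the only electrophilic site, should secure the second; the hydroxyl para to iodine is capped as the benzyl ether so that only the ortho phenol can close the ring.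

Step 5
Reactants: 9 7-(benzyloxy)-2-[3,4-bis(tert-butyldimethylsilyloxy)phenyl]-4H-chromen-4-one
Product: 11 (2S,4S)-7-(benzyloxy)-2-[3,4-bis(tert-butyldimethylsilyloxy)phenyl]chroman-4-ol (2,4-cis), via flavanone 10 (not isolated)
Conditions: [Ru(cod)(2-methylallyl)2] (5 mol%), (R,R)-SINpEt·HBF4 (1,3-bis[(1R)-1-(naphthalen-1-yl)ethyl]-4,5-dihydroimidazolium tetrafluoroborate, 10 mol%), KOtBu (10 mol%, consumed in preforming the catalyst), H2 (100 bar), toluene/n-hexane, 25 °C
Reagents that add atoms: none
Why: Ruthenium–NHC-catalysed asymmetric hydrogenation, a reaction established for flavones, in which the chiral carbene ligand directs hydrogen to one face of the C2=C3 bond and so sets C2 (S), after which the ketone of flavanone 10 is reduced under substrate control to the 2,4-cis alcohol, whose C4 configuration is of no consequence because step 6 removes it.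

Step 6
Reactants: 11 (2S,4S)-7-(benzyloxy)-2-[3,4-bis(tert-butyldimethylsilyloxy)phenyl]chroman-4-ol
Product: 10 (2S)-7-(benzyloxy)-2-[3,4-bis(tert-butyldimethylsilyloxy)phenyl]chroman-4-one
Conditions: Dess–Martin periodinane, CH2Cl2, 0 °C → rt
Reagents that add atoms: none
Why: Dess–Martin oxidation of the secondary benzylic alcohol to the ketone under non-basic conditions, so that the C2 stereocentre, which is labile only through base-induced ring opening, and both kinds of ether stay untouched.

Step 7
Reactants: 10 (2S)-7-(benzyloxy)-2-[3,4-bis(tert-butyldimethylsilyloxy)phenyl]chroman-4-one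
Product: 12 (2S)-7-(benzyloxy)-2-[3,4-bis(tert-butyldimethylsilyloxy)phenyl]-4-(trimethylsilyloxy)-2H-chromene
Conditions: TMSOTf, Et3N, CH2Cl2, 0 °C; used crude
Reagents that add atoms: trimethylsilyl trifluoromethanesulfonate, C[Si](C)(C)OS(=O)(=O)C(F)(F)F
Why: Soft enolisation (silyl triflate with a tertiary amine) silylates the carbonyl oxygen and then removes a C3 proton, giving the silyl enol ether without a free enolate, so that β-elimination of the ring oxygen and with it racemisation at C2 should be avoided.

Step 8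
Reactants: 12 (2S)-7-(benzyloxy)-2-[3,4-bis(tert-butyldimethylsilyloxy)phenyl]-4-(trimethylsilyloxy)-2H-chromene
Product: 14 (2R,3R)-7-(benzyloxy)-2-[3,4-bis(tert-butyldimethylsilyloxy)phenyl]-3-hydroxychroman-4-one, via silyloxy epoxide 13 (not isolated)
Conditions: DMDO (acetone solution), CH2Cl2, −40 → 0 °C; then citric acid, MeOH/H2O, 0 °C
Reagents that add atoms: dimethyldioxirane, CC1(C)OO1
Why: Rubottom oxidation, in which the dioxirane epoxidises the electron-rich enol ether on the face opposite the adjacent C2 aryl group and mild acid hydrolysis of the silyloxy epoxide gives the α-hydroxy ketone with the 3-hydroxyl trans to the aryl group (3R), the diequatorial arrangement that is also thermodynamically preferred.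

Step 9
Reactants: 14 (2R,3R)-7-(benzyloxy)-2-[3,4-bis(tert-butyldimethylsilyloxy)phenyl]-3-hydroxychroman-4-one
Product: 15 (2R,3R)-2-[3,4-bis(tert-butyldimethylsilyloxy)phenyl]-3,7-dihydroxychroman-4-one
Conditions: H2 (1 atm), Pd/C (10 wt%), EtOAc, rt
Reagents that add atoms: none
Why: Hydrogenolysis of the benzyl aryl ether over palladium on carbon in a neutral aprotic solvent, conditions under which the aryl silyl ethers, the ketone and the cyclic benzylic C2–O bond are expected to survive.

Step 10
Reactants: 15 (2R,3R)-2-[3,4-bis(tert-butyldimethylsilyloxy)phenyl]-3,7-dihydroxychroman-4-one; 16 geraniol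
Product: 17 (2R,3R)-2-[3,4-bis(tert-butyldimethylsilyloxy)phenyl]-7-{[(2E)-3,7-dimethylocta-2,6-dien-1-yl]oxy}-3-hydroxychroman-4-one
Conditions: PPh3, DIAD, THF, 0 °C → rt
Reagents that add atoms: none
Why: Mitsunobu etherification, in which the acidic 7-phenol (para to the carbonyl) is the pronucleophile and the primary allylic alcohol geraniol is activated much faster than the hindered, carbonyl-hydrogen-bonded secondary 3-hydroxyl, so that SN2 displacement at C1 of geraniol should give the (E)-geranyl ether under neutral conditions that do not touch C2 or C3.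

Step 11
Reactants: 17 (2R,3R)-2-[3,4-bis(tert-butyldimethylsilyloxy)phenyl]-7-{[(2E)-3,7-dimethylocta-2,6-dien-1-yl]oxy}-3-hydroxychroman-4-one
Product: 18 (2R,3R)-2-(3,4-dihydroxyphenyl)-7-{[(2E)-3,7-dimethylocta-2,6-dien-1-yl]oxy}-3-hydroxychroman-4-one (the target)
Conditions: TBAF, AcOH (1:1), THF, 0 °C
Reagents that add atoms: none
Why: Fluoride cleavage of the two aryl silyl ethers, buffered with acetic acid so that the base-sensitive dihydroflavonol (ring opening, epimerisation, catechol oxidation) and the allylic geranyl ether are not harmed.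

**Compound list**

1 | 3-(benzyloxy)phenol | Oc1cccc(OCc2ccccc2)c1 | starting material
2 | 5-(benzyloxy)-2-iodophenol | Oc1cc(OCc2ccccc2)ccc1I | intermediate
3 | 3,4-dihydroxybenzaldehyde | O=Cc1ccc(O)c(O)c1 | starting material
4 | 3,4-bis(tert-butyldimethylsilyloxy)benzaldehyde | O=Cc1ccc(O[Si](C)(C)C(C)(C)C)c(O[Si](C)(C)C(C)(C)C)c1 | intermediate
5 | 4-ethynyl-1,2-bis(tert-butyldimethylsilyloxy)benzene | C#Cc1ccc(O[Si](C)(C)C(C)(C)C)c(O[Si](C)(C)C(C)(C)C)c1 | intermediate
6 | carbon monoxide | [C-]#[O+] | starting material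
7 | ynone, 1-[4-(benzyloxy)-2-hydroxyphenyl]-3-[3,4-bis(tert-butyldimethylsilyloxy)phenyl]prop-2-yn-1-one (not isolated) | O=C(C#Cc1ccc(O[Si](C)(C)C(C)(C)C)c(O[Si](C)(C)C(C)(C)C)c1)c1ccc(OCc2ccccc2)cc1O | intermediate
8 | enaminone, 1-[4-(benzyloxy)-2-hydroxyphenyl]-3-[3,4-bis(tert-butyldimethylsilyloxy)phenyl]-3-(diethylamino)prop-2-en-1-one, drawn as the E isomer, geometry not fixed (not isolated) | CCN(CC)/C(=C/C(=O)c1ccc(OCc2ccccc2)cc1O)c1ccc(O[Si](C)(C)C(C)(C)C)c(O[Si](C)(C)C(C)(C)C)c1 | intermediate
9 | 7-(benzyloxy)-2-[3,4-bis(tert-butyldimethylsilyloxy)phenyl]-4H-chromen-4-one | O=C1C=C(c2ccc(O[Si](C)(C)C(C)(C)C)c(O[Si](C)(C)C(C)(C)C)c2)Oc2cc(OCc3ccccc3)ccc12 | intermediate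
10 | (2S)-7-(benzyloxy)-2-[3,4-bis(tert-butyldimethylsilyloxy)phenyl]chroman-4-one | c1ccccc1COc1ccc2c(c1)O[C@H](c1ccc(O[Si](C)(C)C(C)(C)C)c(O[Si](C)(C)C(C)(C)C)c1)CC2=O | intermediate
11 | (2S,4S)-7-(benzyloxy)-2-[3,4-bis(tert-butyldimethylsilyloxy)phenyl]chroman-4-ol (2,4-cis) | c1ccccc1COc1ccc2c(c1)O[C@H](c1ccc(O[Si](C)(C)C(C)(C)C)c(O[Si](C)(C)C(C)(C)C)c1)C[C@@H]2O | intermediate
12 | (2S)-7-(benzyloxy)-2-[3,4-bis(tert-butyldimethylsilyloxy)phenyl]-4-(trimethylsilyloxy)-2H-chromene | c1ccccc1COc1ccc2c(c1)O[C@H](c1ccc(O[Si](C)(C)C(C)(C)C)c(O[Si](C)(C)C(C)(C)C)c1)C=C2O[Si](C)(C)C | intermediate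
13 | silyloxy epoxide, the 3,4-epoxide of 12 with the oxirane oxygen trans to the C2 aryl group (not isolated) | c1ccccc1COc1ccc2c(c1)O[C@H](c1ccc(O[Si](C)(C)C(C)(C)C)c(O[Si](C)(C)C(C)(C)C)c1)[C@H]3O[C@@]23O[Si](C)(C)C | intermediate
14 | (2R,3R)-7-(benzyloxy)-2-[3,4-bis(tert-butyldimethylsilyloxy)phenyl]-3-hydroxychroman-4-one | c1ccccc1COc1ccc2c(c1)O[C@H](c1ccc(O[Si](C)(C)C(C)(C)C)c(O[Si](C)(C)C(C)(C)C)c1)[C@@H](O)C2=O | intermediate
15 | (2R,3R)-2-[3,4-bis(tert-butyldimethylsilyloxy)phenyl]-3,7-dihydroxychroman-4-one | Oc1ccc2c(c1)O[C@H](c1ccc(O[Si](C)(C)C(C)(C)C)c(O[Si](C)(C)C(C)(C)C)c1)[C@@H](O)C2=O | intermediate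
16 | geraniol, (2E)-3,7-dimethylocta-2,6-dien-1-ol | CC(C)=CCC/C(C)=C/CO | starting material
17 | (2R,3R)-2-[3,4-bis(tert-butyldimethylsilyloxy)phenyl]-7-{[(2E)-3,7-dimethylocta-2,6-dien-1-yl]oxy}-3-hydroxychroman-4-one | CC(C)=CCC/C(C)=C/COc1ccc2c(c1)O[C@H](c1ccc(O[Si](C)(C)C(C)(C)C)c(O[Si](C)(C)C(C)(C)C)c1)[C@@H](O)C2=O | intermediate
18 | (2R,3R)-2-(3,4-dihydroxyphenyl)-7-{[(2E)-3,7-dimethylocta-2,6-dien-1-yl]oxy}-3-hydroxychroman-4-one | CC(C)=CCC/C(C)=C/COc1ccc2c(c1)O[C@H](c1ccc(O)c(O)c1)[C@@H](O)C2=O | target

**Summary**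

Total step count: 11.
Longest linear sequence: 10 steps (from 3 through steps 2 to 11); the ring-A branch from 1 is 9 steps.

**Steps most likely to fail**

1. Step 4. The aryl silyl ethers may be stripped by hot amine and phenoxide, or C–C coupling may outrun CO insertion and lead to five-membered-ring closure. The fallback sets out from 2 and comes back at 9, and separates coupling from ring closure. Acetylation of 2 (Ac2O, pyridine, CH2Cl2) would give 5-(benzyloxy)-2-iodophenyl acetate F1, whose blocked phenol cannot cyclise. Carbonylative Sonogashira coupling of F1 with 5 under a CO balloon at room temperature (PdCl2(PPh3)2, Et3N, THF) would give the isolated O-acetyl ynone, 5-(benzyloxy)-2-{3-[3,4-bis(tert-butyldimethylsilyloxy)phenyl]prop-2-ynoyl}phenyl acetate F2. Treatment of F2 with Et2NH at room temperature would add the amine to the triple bond and aminolyse the acetate, and the resulting enaminone 8 would close to flavone 9.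

2. Step 5. Facial discrimination may be poor on this bulky, electron-rich flavone, or hydrogenation may stop at mixtures. The fallback sets out from 9 and comes back at 10, replacing catalyst control in the hydrogenation by a kinetic resolution. An achiral copper hydride 1,4-reduction (Cu(OAc)2, 1,2-bis(diphenylphosphino)benzene, diethoxymethylsilane, t-BuOH, toluene, rt) would give racemic 7-(benzyloxy)-2-[3,4-bis(tert-butyldimethylsilyloxy)phenyl]chroman-4-one F3. Asymmetric transfer hydrogenation of F3 (RhCl(Cp*)[(R,R)-TsDPEN] or its antipode, whichever reduces the (2R) ketone faster, HCO2H/Et3N, EtOAc, rt, stopped just past half conversion) would reduce the unwanted enantiomer to (2R,4R)-7-(benzyloxy)-2-[3,4-bis(tert-butyldimethylsilyloxy)phenyl]chroman-4-ol F4. F4 would be removed by chromatography, leaving the (2S)-flavanone 10.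

3. Step 7. Under the silyl triflate, ring C may open by β-elimination of the ring-A oxygen (retro-oxa-Michael), which would erode the C2 configuration before C3 is oxidised. The fallback sets out from 11 and comes back at 14, and uses no enol derivative of the flavanone. Dehydration of 11 with Burgess reagent (toluene, 50 °C) would give (2S)-7-(benzyloxy)-2-[3,4-bis(tert-butyldimethylsilyloxy)phenyl]-2H-chromene F5. Dihydroxylation of F5 (OsO4 cat., NMO, acetone/H2O) anti to the aryl group would give (2R,3S,4S)-7-(benzyloxy)-2-[3,4-bis(tert-butyldimethylsilyloxy)phenyl]chromane-3,4-diol F6 (2,3-trans, 3,4-cis). Selective oxidation of the benzylic C4 alcohol of F6 with MnO2 (CH2Cl2, rt) would return the route to 14.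

**Further compounds**

F1 | step 4 | 5-(benzyloxy)-2-iodophenyl acetate | CC(=O)Oc1cc(OCc2ccccc2)ccc1I
F2 | step 4 | 5-(benzyloxy)-2-{3-[3,4-bis(tert-butyldimethylsilyloxy)phenyl]prop-2-ynoyl}phenyl acetate | CC(=O)Oc1cc(OCc2ccccc2)ccc1C(=O)C#Cc1ccc(O[Si](C)(C)C(C)(C)C)c(O[Si](C)(C)C(C)(C)C)c1
F3 | step 5 | racemic 7-(benzyloxy)-2-[3,4-bis(tert-butyldimethylsilyloxy)phenyl]chroman-4-one | O=C1CC(c2ccc(O[Si](C)(C)C(C)(C)C)c(O[Si](C)(C)C(C)(C)C)c2)Oc2cc(OCc3ccccc3)ccc12
F4 | step 5 | (2R,4R)-7-(benzyloxy)-2-[3,4-bis(tert-butyldimethylsilyloxy)phenyl]chroman-4-ol | c1ccccc1COc1ccc2c(c1)O[C@@H](c1ccc(O[Si](C)(C)C(C)(C)C)c(O[Si](C)(C)C(C)(C)C)c1)C[C@H]2O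
F5 | step 7 | (2S)-7-(benzyloxy)-2-[3,4-bis(tert-butyldimethylsilyloxy)phenyl]-2H-chromene | c1ccccc1COc1ccc2c(c1)O[C@H](c1ccc(O[Si](C)(C)C(C)(C)C)c(O[Si](C)(C)C(C)(C)C)c1)C=C2
F6 | step 7 | (2R,3S,4S)-7-(benzyloxy)-2-[3,4-bis(tert-butyldimethylsilyloxy)phenyl]chromane-3,4-diol | c1ccccc1COc1ccc2c(c1)O[C@H](c1ccc(O[Si](C)(C)C(C)(C)C)c(O[Si](C)(C)C(C)(C)C)c1)[C@@H](O)[C@H]2O
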